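**Retrosynthetic overview**
1. Numbering: carbocycle C1–C10 (C1–C3 methylenes, C4 methyl-bearing oxirane carbon, C5 oxirane CH, C6 ester carbinol, C7 and C8 ring fusion, C9 carbinol, C10 methyl-bearing CH); lactone C7–C11–C12(=O)–O–C8 with exocyclic C13. The plan rests on C6 of the ten-membered ring being a carbinol carbon flanked by the ring-cis C4=C5 alkene (the later oxirane) and by fusion carbon C7 of the trans-γ-lactone, which makes C5–C6 the bond between an alkenyl metal and an aldehyde.
2. Endgame, backwards: the C9 silyl ether, the C6 senecioate, the C4/C5 oxirane (oxygen delivered from the C6 hydroxyl) and the C11=C13 methylene are stripped to the ten-membered Z-allylic alcohol 25.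
3. Key disconnection C5–C6: chromium-mediated, nickel-catalysed ring closure of the Z-alkenyl iodide/aldehyde 23.
4. 23 comes from a syn-aldol/lactonisation of succinate imide 17 with α-silyloxy aldehyde 14 (C7–C8 bond, centres C7 and C8); 14 comes from (R)-citronellal (C10), proline α-aminoxylation (C9) and carbocupration of propyne (Z C4=C5–I).
5. Ring order: γ-lactone (step 10), ten-membered carbocycle (step 14), oxirane (step 18).

Key step: step 14

Remark: (R)-citronellal of high enantiomeric purity, propyne, (S)-4-benzyloxazolidin-2-one and methyl 4-chloro-4-oxobutanoate are taken as commercial; the locants in the names of 25–33 follow the numbering of line 1 (germacrane numbering).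

**Step 1**
Reactants: 1 (R)-citronellal
Product: 3 (2R,3R)-3,7-dimethyl-2-(phenylaminooxy)oct-6-en-1-ol, via α-aminoxy aldehyde 2 (not isolated)
Conditions: PhNO, L-proline (20 mol %), CHCl3, 4 °C; then NaBH4, EtOH, 0 °C
Reagents that add atoms: nitrosobenzene O=Nc1ccccc1
Why: Proline-catalysed α-aminoxylation (O-selective nitroso aldol of the enamine) should oxygenate C9 under catalyst control, L-proline giving the 2R centre irrespective of the adjacent methyl-bearing centre (C10, from the chiral pool), and in situ borohydride reduction traps the epimerisable aldehyde 2.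

**Step 2**
Reactants: 3 (2R,3R)-3,7-dimethyl-2-(phenylaminooxy)oct-6-en-1-ol
Product: 4 (2R,3R)-3,7-dimethyloct-6-ene-1,2-diol
Conditions: Zn dust, AcOH, EtOH, 25 °C
Reagents that add atoms: none
Why: Dissolving-metal reduction of the N–O bond should release the secondary alcohol and aniline without touching the trisubstituted alkene or either stereocentre.

**Step 3**
Reactants: 4 (2R,3R)-3,7-dimethyloct-6-ene-1,2-diol
Product: 5 (2R,3R)-1,2-bis(tert-butyldimethylsilyloxy)-3,7-dimethyloct-6-ene
Conditions: TBSOTf, 2,6-lutidine, CH2Cl2, 0 °C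
Reagents that add atoms: tert-butyldimethylsilyl triflate CC(C)(C)[Si](C)(C)OS(=O)(=O)C(F)(F)F
Why: Silylation with the silyl triflate should cap both hydroxyls, the hindered secondary one included, as ethers that withstand ozone, phosphonium bromination and organomagnesium/organocopper reagents.

**Step 4**
Reactants: 5 (2R,3R)-1,2-bis(tert-butyldimethylsilyloxy)-3,7-dimethyloct-6-ene
Product: 7 (4R,5R)-5,6-bis(tert-butyldimethylsilyloxy)-4-methylhexan-1-ol, via aldehyde 6 (not isolated)
Conditions: O3, CH2Cl2/MeOH, −78 °C; then NaBH4, −78 → 0 °C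
Reagents that add atoms: ozone [O-][O+]=O
Why: Ozonolysis with reductive work-up should excise the isopropylidene terminus of the only alkene and leave C3 as a primary alcohol, silyl ethers being inert to both reagents.

**Step 5**
Reactants: 7 (4R,5R)-5,6-bis(tert-butyldimethylsilyloxy)-4-methylhexan-1-ol
Product: 8 (2R,3R)-6-bromo-1,2-bis(tert-butyldimethylsilyloxy)-3-methylhexane
Conditions: CBr4, PPh3, CH2Cl2, 0 °C
Reagents that add atoms: carbon tetrabromide BrC(Br)(Br)Br
Why: The Appel reaction converts an unhindered primary alcohol into the bromide under near-neutral conditions that silyl ethers tolerate.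

**Step 6**
Reactants: 8 (2R,3R)-6-bromo-1,2-bis(tert-butyldimethylsilyloxy)-3-methylhexane; 9 propyne
Product: 12 (1Z,6R,7R)-7,8-bis(tert-butyldimethylsilyloxy)-1-iodo-2,6-dimethyloct-1-ene, via Grignard reagent 10 (not isolated), via alkenylcopper 11 (not isolated)
Conditions: Mg, Et2O, 35 °C; CuBr·SMe2, Et2O/Me2S, −45 °C; 9, −25 °C; I2, −78 → 0 °C
Reagents that add atoms: iodine II
Why: Carbocupration of a terminal alkyne by an alkylcopper is a syn addition that places the alkyl group (C3) on the internal carbon and copper on the terminal carbon cis to it, and iodinolysis of the alkenylcopper with retention should give the Z-alkenyl iodide (C3 cis to iodine).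

**Step 7**
Reactants: 12 (1Z,6R,7R)-7,8-bis(tert-butyldimethylsilyloxy)-1-iodo-2,6-dimethyloct-1-ene
Product: 13 (2R,3R,7Z)-2-(tert-butyldimethylsilyloxy)-8-iodo-3,7-dimethyloct-7-en-1-ol
Conditions: HF·pyridine, pyridine, THF, 0 °C
Reagents that add atoms: none
Why: Selective desilylation: buffered HF·pyridine should cleave the unhindered primary silyl ether well before the secondary one, which is shielded by the adjacent methyl-bearing carbon.

**Step 8**
Reactants: 13 (2R,3R,7Z)-2-(tert-butyldimethylsilyloxy)-8-iodo-3,7-dimethyloct-7-en-1-ol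
Product: 14 (2R,3R,7Z)-2-(tert-butyldimethylsilyloxy)-8-iodo-3,7-dimethyloct-7-enal
Conditions: Dess–Martin periodinane, NaHCO3, CH2Cl2, 0 → 25 °C
Reagents that add atoms: none
Why: Dess–Martin oxidation under buffered conditions should give the α-silyloxy aldehyde without epimerising C9, and the aldehyde is used directly.

**Step 9**
Reactants: 15 (S)-4-benzyloxazolidin-2-one; 16 methyl 4-chloro-4-oxobutanoate
Product: 17 methyl 4-[(4S)-4-benzyl-2-oxooxazolidin-3-yl]-4-oxobutanoate
Conditions: n-BuLi, THF, −78 °C; then 16, −78 → 0 °C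
Reagents that add atoms: none
Why: N-Acylation of the lithiated oxazolidinone by an acid chloride is the standard imide synthesis, the far less electrophilic methyl ester staying intact at low temperature.

**Step 10**
Reactants: 14 (2R,3R,7Z)-2-(tert-butyldimethylsilyloxy)-8-iodo-3,7-dimethyloct-7-enal; 17 methyl 4-[(4S)-4-benzyl-2-oxooxazolidin-3-yl]-4-oxobutanoate
Product: 19 (4S)-4-benzyl-3-{(2S,3S)-2-[(1R,2R,6Z)-1-(tert-butyldimethylsilyloxy)-7-iodo-2,6-dimethylhept-6-enyl]-5-oxooxolane-3-carbonyl}oxazolidin-2-one, via aldol adduct 18 (not isolated)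
Conditions: 17, Bu2BOTf, i-Pr2NEt, CH2Cl2, −78 → 0 °C; 14, −78 → 0 °C; pH 7 buffer, MeOH, H2O2, 0 °C; then PPTS (cat.), PhMe, 50 °C
Reagents that add atoms: none
Why: Evans syn-aldol reaction followed by lactonisation: soft enolisation should give the Z-boron enolate of the imide (not of the ester), whose chair Zimmerman–Traxler transition state with the (S)-benzyl auxiliary sets C7 (S) and C8 (S) syn, a sense reinforced by the Cornforth/Felkin preference of the (R)-α-silyloxy aldehyde for C8–O anti to C9–O, and the γ-hydroxy ester of 18 then closes to the trans-disubstituted γ-lactone with loss of methanol.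

**Step 11**
Reactants: 19 (4S)-4-benzyl-3-{(2S,3S)-2-[(1R,2R,6Z)-1-(tert-butyldimethylsilyloxy)-7-iodo-2,6-dimethylhept-6-enyl]-5-oxooxolane-3-carbonyl}oxazolidin-2-one
Product: 21 (2S,3S)-2-[(1R,2R,6Z)-1-(tert-butyldimethylsilyloxy)-7-iodo-2,6-dimethylhept-6-enyl]-5-oxooxolane-3-carboxylic acid, via peroxy acid 20 (not isolated)
Conditions: LiOH, H2O2, THF/H2O, 0 °C; Na2SO3; HCl to pH 3
Reagents that add atoms: hydrogen peroxide OO
Why: Hydroperoxide-mediated imide cleavage attacks the exocyclic carbonyl selectively and releases the auxiliary, any lactone opened by hydroxide closing again on acidification and the trans C7/C8 arrangement being the thermodynamically favoured one.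

**Step 12**
Reactants: 21 (2S,3S)-2-[(1R,2R,6Z)-1-(tert-butyldimethylsilyloxy)-7-iodo-2,6-dimethylhept-6-enyl]-5-oxooxolane-3-carboxylic acid
Product: 22 (4R,5S)-5-[(1R,2R,6Z)-1-(tert-butyldimethylsilyloxy)-7-iodo-2,6-dimethylhept-6-enyl]-4-(hydroxymethyl)oxolan-2-one
Conditions: BH3·SMe2, THF, 0 → 25 °C; MeOH
Reagents that add atoms: none
Why: Chemoselective borane reduction: the acid is reduced through its acyloxyborane far faster than the lactone is attacked or the hindered, electron-poor iodoalkene is hydroborated.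

**Step 13**
Reactants: 22 (4R,5S)-5-[(1R,2R,6Z)-1-(tert-butyldimethylsilyloxy)-7-iodo-2,6-dimethylhept-6-enyl]-4-(hydroxymethyl)oxolan-2-one
Product: 23 (2S,3S)-2-[(1R,2R,6Z)-1-(tert-butyldimethylsilyloxy)-7-iodo-2,6-dimethylhept-6-enyl]-5-oxooxolane-3-carbaldehyde
Conditions: Dess–Martin periodinane, NaHCO3, CH2Cl2, 0 °C
Reagents that add atoms: none
Why: Dess–Martin oxidation under buffered, base-free conditions should give the β-acyloxy aldehyde without β-elimination of the lactone oxygen or epimerisation at C7, and the crude aldehyde goes straight into the ring closure.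

**Step 14**
Reactants: 23 (2S,3S)-2-[(1R,2R,6Z)-1-(tert-butyldimethylsilyloxy)-7-iodo-2,6-dimethylhept-6-enyl]-5-oxooxolane-3-carbaldehyde
Product: 25 (4Z,6S,7R,8S,9R,10R)-9-(tert-butyldimethylsilyloxy)-6-hydroxy-13-norgermacr-4-en-12,8-olide, via alkenylchromium 24 (not isolated)
Conditions: CrCl2 (8 equiv), NiCl2 (2 mol %), degassed DMSO/THF, 25 °C, slow addition of 23 (final 0.003 M)
Reagents that add atoms: none
Why: Nozaki–Hiyama–Kishi reaction: zerovalent nickel, generated from NiCl2 by divalent chromium, inserts into the C5–I bond with retention of the Z geometry, the alkenyl group passes to trivalent chromium, and the alkenylchromium 24 adds to the C6 aldehyde. The closest known reaction type is the CrCl2/NiCl2-mediated intramolecular alkenyl iodide–aldehyde coupling that closes medium-ring allylic alcohols. The ten-membered carbocycle is closed by a 10-exo-trig 1,2-addition of C5 to the C6 carbonyl, run under high dilution with slow addition of 23. The new C6 centre is controlled by the adjacent C7 centre through a Felkin–Anh arrangement in which C5 approaches anti to the C7–C8 bond with the carbonyl oxygen on the side of C11, which should give the 6S alcohol (hydroxyl syn to C11, the configuration that is 6R in the target once epoxidation changes the priorities). The step needs attack on the aldehyde only, no β-elimination or C7 epimerisation of the β-acyloxy aldehyde, retention of the alkene geometry and ring closure in preference to oligomerisation. These are secured by the low basicity and aldehyde selectivity of the alkenylchromium, by the stereoretentive nickel insertion, and by the Z-iodide and the trans-lactone, which turn the two chain ends towards each other.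

**Step 15**
Reactants: 25 (4Z,6S,7R,8S,9R,10R)-9-(tert-butyldimethylsilyloxy)-6-hydroxy-13-norgermacr-4-en-12,8-olide
Product: 26 (4Z,6S,7S,8S,9R,10R)-9-(tert-butyldimethylsilyloxy)-6-(triethylsilyloxy)-13-norgermacr-4-en-12,8-olide
Conditions: TESOTf, 2,6-lutidine, CH2Cl2, −78 °C
Reagents that add atoms: triethylsilyl triflate CC[Si](CC)(CC)OS(=O)(=O)C(F)(F)F
Why: Silyl protection of the C6 hydroxyl ensures that no C6 alkoxide sits next to the lactone during the enolate step, where acyl transfer from O8 to O6 could otherwise relocate the lactone.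

**Step 16**
Reactants: 26 (4Z,6S,7S,8S,9R,10R)-9-(tert-butyldimethylsilyloxy)-6-(triethylsilyloxy)-13-norgermacr-4-en-12,8-olide
Product: 29 (4Z,6S,7S,8S,9R,10R)-9-(tert-butyldimethylsilyloxy)-6-(triethylsilyloxy)germacra-4,11(13)-dien-12,8-olide, via Mannich base 27 (not isolated), via ammonium iodide 28 (not isolated)
Conditions: LiN(i-Pr)2, THF, −78 °C; CH2=NMe2+ I−, −78 → 0 °C; then MeI, MeOH, 25 °C; then NaHCO3 (aq), EtOAc, 25 °C
Reagents that add atoms: N,N-dimethylmethyleneiminium iodide C=[N+](C)C.[I-]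
Why: The Mannich reaction of the lactone enolate with the preformed iminium salt, N-methylation and base-induced β-elimination of trimethylamine constitute the standard α-methylenation of γ-lactones, the transient C11 centre of 27 being erased and C7 (β to the carbonyl) left untouched.

**Step 17**
Reactants: 29 (4Z,6S,7S,8S,9R,10R)-9-(tert-butyldimethylsilyloxy)-6-(triethylsilyloxy)germacra-4,11(13)-dien-12,8-olide
Product: 30 (4Z,6S,7R,8S,9R,10R)-9-(tert-butyldimethylsilyloxy)-6-hydroxygermacra-4,11(13)-dien-12,8-olide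
Conditions: PPTS, MeOH/CH2Cl2, 0 °C
Reagents that add atoms: none
Why: Acid-catalysed methanolysis should remove the triethylsilyl ether selectively, the hindered tert-butyldimethylsilyl ether at C9 reacting far more slowly and the exocyclic enoate being inert to mild acid.

**Step 18**
Reactants: 30 (4Z,6S,7R,8S,9R,10R)-9-(tert-butyldimethylsilyloxy)-6-hydroxygermacra-4,11(13)-dien-12,8-olide
Product: 31 (4R,5S,6R,7R,8S,9R,10R)-9-(tert-butyldimethylsilyloxy)-4,5-epoxy-6-hydroxygermacr-11(13)-en-12,8-olide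
Conditions: VO(acac)2 (5 mol %), t-BuOOH, CH2Cl2, 0 °C
Reagents that add atoms: tert-butyl hydroperoxide CC(C)(C)OO
Why: Hydroxyl-directed vanadium-catalysed epoxidation: the C6 alkoxide binds the metal and the peroxide oxygen is delivered to the C4=C5 face syn to it in the conformer that avoids A(1,3) strain between C3 and the C6 substituents (C6–H in the alkene plane), which should give the threo epoxy alcohol with the 4R,5S oxirane, while the electron-poor C11=C13 alkene does not react.

**Step 19**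
Reactants: 31 (4R,5S,6R,7R,8S,9R,10R)-9-(tert-butyldimethylsilyloxy)-4,5-epoxy-6-hydroxygermacr-11(13)-en-12,8-olide
Product: 32 (4R,5S,6R,7R,8S,9R,10R)-9-(tert-butyldimethylsilyloxy)-4,5-epoxy-6-(3-methylbut-2-enoyloxy)germacr-11(13)-en-12,8-olide
Conditions: 3-methylbut-2-enoyl chloride, pyridine, DMAP (20 mol %), CH2Cl2, 0 → 25 °C
Reagents that add atoms: 3-methylbut-2-enoyl chloride CC(C)=CC(Cl)=O
Why: DMAP-catalysed acylation of the only free hydroxyl, with pyridine in place of a trialkylamine so that the acid chloride is not dehydrohalogenated to the vinylketene that leads to the deconjugated ester.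

**Step 20**
Reactants: 32 (4R,5S,6R,7R,8S,9R,10R)-9-(tert-butyldimethylsilyloxy)-4,5-epoxy-6-(3-methylbut-2-enoyloxy)germacr-11(13)-en-12,8-olide
Product: 33 (4R,5S,6R,7S,8S,9R,10R)-4,5-epoxy-9-hydroxy-6-(3-methylbut-2-enoyloxy)germacr-11(13)-en-12,8-olide (CNP0119422.2)
Conditions: HF·pyridine, pyridine, THF, 0 → 25 °C
Reagents that add atoms: none
Why: Fluoride-mediated desilylation under pyridine buffering should free the C9 hydroxyl without acid strong enough to open the oxirane or base able to add to the methylene lactone or shift the ester.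

**Compound list**
1 | (R)-citronellal | O=CC[C@H](C)CCC=C(C)C | starting material
2 | (2R,3R)-3,7-dimethyl-2-(phenylaminooxy)oct-6-enal | O=C[C@H](ONc1ccccc1)[C@H](C)CCC=C(C)C | intermediate
3 | (2R,3R)-3,7-dimethyl-2-(phenylaminooxy)oct-6-en-1-ol | OC[C@H](ONc1ccccc1)[C@H](C)CCC=C(C)C | intermediate
4 | (2R,3R)-3,7-dimethyloct-6-ene-1,2-diol | OC[C@H](O)[C@H](C)CCC=C(C)C | intermediate
5 | (2R,3R)-1,2-bis(tert-butyldimethylsilyloxy)-3,7-dimethyloct-6-ene | CC(C)(C)[Si](C)(C)OC[C@H](O[Si](C)(C)C(C)(C)C)[C@H](C)CCC=C(C)C | intermediate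
6 | (4R,5R)-5,6-bis(tert-butyldimethylsilyloxy)-4-methylhexanal | CC(C)(C)[Si](C)(C)OC[C@H](O[Si](C)(C)C(C)(C)C)[C@H](C)CCC=O | intermediate
7 | (4R,5R)-5,6-bis(tert-butyldimethylsilyloxy)-4-methylhexan-1-ol | CC(C)(C)[Si](C)(C)OC[C@H](O[Si](C)(C)C(C)(C)C)[C@H](C)CCCO | intermediate
8 | (2R,3R)-6-bromo-1,2-bis(tert-butyldimethylsilyloxy)-3-methylhexane | CC(C)(C)[Si](C)(C)OC[C@H](O[Si](C)(C)C(C)(C)C)[C@H](C)CCCBr | intermediate
9 | propyne | CC#C | starting material
10 | [(4R,5R)-5,6-bis(tert-butyldimethylsilyloxy)-4-methylhexyl]magnesium bromide | CC(C)(C)[Si](C)(C)OC[C@H](O[Si](C)(C)C(C)(C)C)[C@H](C)CCC[Mg]Br | intermediate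
11 | [(1Z,6R,7R)-7,8-bis(tert-butyldimethylsilyloxy)-2,6-dimethyloct-1-enyl]copper | CC(C)(C)[Si](C)(C)OC[C@H](O[Si](C)(C)C(C)(C)C)[C@H](C)CCC/C(C)=C\[Cu] | intermediate
12 | (1Z,6R,7R)-7,8-bis(tert-butyldimethylsilyloxy)-1-iodo-2,6-dimethyloct-1-ene | CC(C)(C)[Si](C)(C)OC[C@H](O[Si](C)(C)C(C)(C)C)[C@H](C)CCC/C(C)=C\I | intermediate
13 | (2R,3R,7Z)-2-(tert-butyldimethylsilyloxy)-8-iodo-3,7-dimethyloct-7-en-1-ol | OC[C@H](O[Si](C)(C)C(C)(C)C)[C@H](C)CCC/C(C)=C\I | intermediate
14 | (2R,3R,7Z)-2-(tert-butyldimethylsilyloxy)-8-iodo-3,7-dimethyloct-7-enal | O=C[C@H](O[Si](C)(C)C(C)(C)C)[C@H](C)CCC/C(C)=C\I | intermediate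
15 | (S)-4-benzyloxazolidin-2-one | O=C1OC[C@H](Cc2ccccc2)N1 | starting material
16 | methyl 4-chloro-4-oxobutanoate | COC(=O)CCC(Cl)=O | starting material
17 | methyl 4-[(4S)-4-benzyl-2-oxooxazolidin-3-yl]-4-oxobutanoate | COC(=O)CCC(=O)N1[C@@H](Cc2ccccc2)COC1=O | intermediate
18 | methyl (3S,4S,5R,6R,10Z)-3-[(4S)-4-benzyl-2-oxooxazolidine-3-carbonyl]-5-(tert-butyldimethylsilyloxy)-4-hydroxy-11-iodo-6,10-dimethylundec-10-enoate | COC(=O)C[C@@H]([C@H](O)[C@H](O[Si](C)(C)C(C)(C)C)[C@H](C)CCC/C(C)=C\I)C(=O)N1[C@@H](Cc2ccccc2)COC1=O | intermediate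
19 | (4S)-4-benzyl-3-{(2S,3S)-2-[(1R,2R,6Z)-1-(tert-butyldimethylsilyloxy)-7-iodo-2,6-dimethylhept-6-enyl]-5-oxooxolane-3-carbonyl}oxazolidin-2-one | O=C(N1[C@@H](Cc2ccccc2)COC1=O)[C@H]3CC(=O)O[C@@H]3[C@H](O[Si](C)(C)C(C)(C)C)[C@H](C)CCC/C(C)=C\I | intermediate
20 | (2S,3S)-2-[(1R,2R,6Z)-1-(tert-butyldimethylsilyloxy)-7-iodo-2,6-dimethylhept-6-enyl]-5-oxooxolane-3-carboperoxoic acid | OOC(=O)[C@H]1CC(=O)O[C@@H]1[C@H](O[Si](C)(C)C(C)(C)C)[C@H](C)CCC/C(C)=C\I | intermediate
21 | (2S,3S)-2-[(1R,2R,6Z)-1-(tert-butyldimethylsilyloxy)-7-iodo-2,6-dimethylhept-6-enyl]-5-oxooxolane-3-carboxylic acid | OC(=O)[C@H]1CC(=O)O[C@@H]1[C@H](O[Si](C)(C)C(C)(C)C)[C@H](C)CCC/C(C)=C\I | intermediate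
22 | (4R,5S)-5-[(1R,2R,6Z)-1-(tert-butyldimethylsilyloxy)-7-iodo-2,6-dimethylhept-6-enyl]-4-(hydroxymethyl)oxolan-2-one | OC[C@H]1CC(=O)O[C@@H]1[C@H](O[Si](C)(C)C(C)(C)C)[C@H](C)CCC/C(C)=C\I | intermediate
23 | (2S,3S)-2-[(1R,2R,6Z)-1-(tert-butyldimethylsilyloxy)-7-iodo-2,6-dimethylhept-6-enyl]-5-oxooxolane-3-carbaldehyde (key-step precursor) | O=C[C@H]1CC(=O)O[C@@H]1[C@H](O[Si](C)(C)C(C)(C)C)[C@H](C)CCC/C(C)=C\I | intermediate
24 | alkenylchromium dichloride from 23 (CrCl2 group on C5, trivalent chromium) | O=C[C@H]1CC(=O)O[C@@H]1[C@H](O[Si](C)(C)C(C)(C)C)[C@H](C)CCC/C(C)=C\[Cr](Cl)Cl | intermediate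
25 | (4Z,6S,7R,8S,9R,10R)-9-(tert-butyldimethylsilyloxy)-6-hydroxy-13-norgermacr-4-en-12,8-olide (key-step product) | C1C(=O)O[C@@H]2[C@H](O[Si](C)(C)C(C)(C)C)[C@H](C)CCC/C(C)=C\[C@H](O)[C@@H]12 | intermediate
26 | (4Z,6S,7S,8S,9R,10R)-9-(tert-butyldimethylsilyloxy)-6-(triethylsilyloxy)-13-norgermacr-4-en-12,8-olide | C1C(=O)O[C@@H]2[C@H](O[Si](C)(C)C(C)(C)C)[C@H](C)CCC/C(C)=C\[C@H](O[Si](CC)(CC)CC)[C@@H]12 | intermediate
27 | (4Z,6S,7S,8S,9R,10R,11R)-9-(tert-butyldimethylsilyloxy)-13-(dimethylamino)-6-(triethylsilyloxy)germacr-4-en-12,8-olide (C11 drawn as expected, inconsequential) | CN(C)C[C@@H]1C(=O)O[C@@H]2[C@H](O[Si](C)(C)C(C)(C)C)[C@H](C)CCC/C(C)=C\[C@H](O[Si](CC)(CC)CC)[C@@H]12 | intermediate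
28 | N-methyl ammonium iodide of 27 | C[N+](C)(C)C[C@@H]1C(=O)O[C@@H]2[C@H](O[Si](C)(C)C(C)(C)C)[C@H](C)CCC/C(C)=C\[C@H](O[Si](CC)(CC)CC)[C@@H]12.[I-] | intermediate
29 | (4Z,6S,7S,8S,9R,10R)-9-(tert-butyldimethylsilyloxy)-6-(triethylsilyloxy)germacra-4,11(13)-dien-12,8-olide | C=C1C(=O)O[C@@H]2[C@H](O[Si](C)(C)C(C)(C)C)[C@H](C)CCC/C(C)=C\[C@H](O[Si](CC)(CC)CC)[C@@H]12 | intermediate
30 | (4Z,6S,7R,8S,9R,10R)-9-(tert-butyldimethylsilyloxy)-6-hydroxygermacra-4,11(13)-dien-12,8-olide | C=C1C(=O)O[C@@H]2[C@H](O[Si](C)(C)C(C)(C)C)[C@H](C)CCC/C(C)=C\[C@H](O)[C@@H]12 | intermediate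
31 | (4R,5S,6R,7R,8S,9R,10R)-9-(tert-butyldimethylsilyloxy)-4,5-epoxy-6-hydroxygermacr-11(13)-en-12,8-olide | C=C1C(=O)O[C@@H]2[C@H](O[Si](C)(C)C(C)(C)C)[C@H](C)CCC[C@@]3(C)O[C@H]3[C@H](O)[C@@H]12 | intermediate
32 | (4R,5S,6R,7R,8S,9R,10R)-9-(tert-butyldimethylsilyloxy)-4,5-epoxy-6-(3-methylbut-2-enoyloxy)germacr-11(13)-en-12,8-olide | C=C1C(=O)O[C@@H]2[C@H](O[Si](C)(C)C(C)(C)C)[C@H](C)CCC[C@@]3(C)O[C@H]3[C@H](OC(=O)C=C(C)C)[C@@H]12 | intermediate
33 | (4R,5S,6R,7S,8S,9R,10R)-4,5-epoxy-9-hydroxy-6-(3-methylbut-2-enoyloxy)germacr-11(13)-en-12,8-olide (CNP0119422.2) | C=C1C(=O)O[C@@H]2[C@H](O)[C@H](C)CCC[C@@]3(C)O[C@H]3[C@H](OC(=O)C=C(C)C)[C@@H]12 | target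

**Totals**
Total step count: 20. Longest linear sequence: 19 steps (steps 1–8 and 10–20 from (R)-citronellal; step 9 is a one-step side branch).

**Steps most likely to fail**

Step 14 (ring closure). C5 may add to the undesired face of the C6 aldehyde if the conformation of the closing ring overrides the acyclic Felkin–Anh preference, and slow closure would let intermolecular coupling compete. The fallback sets out from 23 and uses the same closure for ring formation only. The 6R-epimeric alcohol, (4Z,6R,7R,8S,9R,10R)-9-(tert-butyldimethylsilyloxy)-6-hydroxy-13-norgermacr-4-en-12,8-olide F1, alone or mixed with 25, is oxidised with Dess–Martin periodinane (NaHCO3, CH2Cl2, 0 °C) to the ten-membered Z-enone F2. F2 is then reduced under Luche conditions (NaBH4, CeCl3, MeOH, −78 °C). Hydride should enter from the ring periphery, the direction from which the ring carbon C5 cannot come, so C6 is set by 1,2-reduction of a ketone instead of by C–C bond formation. The route is rejoined at 25.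

Step 18 (directed epoxidation). Oxygen may be delivered to the wrong alkene face if the ten-membered ring holds the C6 hydroxyl on the face opposite to that predicted by the A(1,3) model.

Step 6 (carbocupration). The thermally labile alkylcopper may decompose, insertion of propyne may be incomplete or multiple, and the valuable bromide would be lost. The fallback sets out from 8 and propyne 9 and builds the same Z-iodide by cross-coupling. Syn-bromoboration of 9 with BBr3 (CH2Cl2, −78 °C) gives (Z)-(2-bromoprop-1-enyl)dibromoborane F3, which pinacol converts into the pinacol boronate F4. Zinc insertion into 8 (Zn dust, LiCl, THF, 50 °C) gives the alkylzinc bromide F5. Negishi coupling of F4 with F5 (Pd[P(t-Bu)3]2 cat., THF, 25 °C) replaces bromine with retention and gives the Z-alkenylboronate F6. Iododeboronation (I2, NaOH, THF/H2O, 0 °C) with retention rejoins the route at 12.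

**Further compounds**
F1 | step 14 | (4Z,6R,7R,8S,9R,10R)-9-(tert-butyldimethylsilyloxy)-6-hydroxy-13-norgermacr-4-en-12,8-olide (C6 epimer of 25) | C1C(=O)O[C@@H]2[C@H](O[Si](C)(C)C(C)(C)C)[C@H](C)CCC/C(C)=C\[C@@H](O)[C@@H]12
F2 | step 14 | (4Z,7S,8S,9R,10R)-9-(tert-butyldimethylsilyloxy)-6-oxo-13-norgermacr-4-en-12,8-olide | C1C(=O)O[C@@H]2[C@H](O[Si](C)(C)C(C)(C)C)[C@H](C)CCC/C(C)=C\C(=O)[C@@H]12
F3 | step 6 | (Z)-(2-bromoprop-1-enyl)dibromoborane | Br/C(C)=C\B(Br)Br
F4 | step 6 | 2-[(Z)-2-bromoprop-1-enyl]-4,4,5,5-tetramethyl-1,3,2-dioxaborolane | Br/C(C)=C\B1OC(C)(C)C(C)(C)O1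
F5 | step 6 | [(4R,5R)-5,6-bis(tert-butyldimethylsilyloxy)-4-methylhexyl]zinc bromide | CC(C)(C)[Si](C)(C)OC[C@H](O[Si](C)(C)C(C)(C)C)[C@H](C)CCC[Zn]Br
F6 | step 6 | 2-[(1Z,6R,7R)-7,8-bis(tert-butyldimethylsilyloxy)-2,6-dimethyloct-1-enyl]-4,4,5,5-tetramethyl-1,3,2-dioxaborolane | CC(C)(C)[Si](C)(C)OC[C@H](O[Si](C)(C)C(C)(C)C)[C@H](C)CCC/C(C)=C\B1OC(C)(C)C(C)(C)O1
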